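**Retrosynthetic overview**

1. Dinklagein A ⇒ its bis-MOM ether. Both phenols are unmasked last with methanolic acid; the C7 prenyl group sits between 6-OMe and O1, so it has no free ortho phenol to cyclise onto.
2. Feature used: the furan C2=C3 bond joins a benzylic CH (C3, attached to C3a) to a carbon at the carboxylic acid oxidation level (C2, bonded to O1 and to the 3-hydroxy-5-methoxyphenyl ring). The furan is therefore opened at C2=C3 to a benzylic phosphonium ylide (C3) and an aryl ester on the C7a oxygen (C2), closed by intramolecular Wittig reaction.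
3. O-Aroyl phosphonium salt ⇒ 2-hydroxybenzylphosphonium bromide + 3-methoxy-5-(methoxymethoxy)benzoic acid; phosphonium salt ⇒ salicyl alcohol ⇒ salicylaldehyde ⇒ 2-prenylphenol (ortho-formylation at the only free ortho carbon).
4. 2-Prenylphenol ⇒ aryl diethylcarbamate (ortho-metalation between carbamate and OMe, then prenyl bromide) ⇒ MOM-vanillin by Dakin-type oxidation.
5. Ring order: both benzene rings are purchased; the furan ring is the only ring formed (step 12).

Key step: step 12

Remark: methyl 3-hydroxy-5-methoxybenzoate and triphenylphosphine hydrobromide are treated as catalogue chemicals; the target has no stereocentre and no stereogenic double bond, so no stereocontrol is needed; ring positions follow benzofuran numbering.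

**Route**

Step 1
Reactants: 1 vanillin
Product: 2 3-methoxy-4-(methoxymethoxy)benzaldehyde
Conditions: MOMCl, i-Pr2NEt, CH2Cl2, 0 °C → rt
Reagents that add atoms: chloromethyl methyl ether, COCCl
Why: Williamson-type O-alkylation of the phenol with the reactive chloromethyl ether masks the future C5 hydroxyl as an acetal that withstands peracid, organolithium, hydride and amine bases.

Step 2
Reactants: 2 3-methoxy-4-(methoxymethoxy)benzaldehyde
Product: 4 3-methoxy-4-(methoxymethoxy)phenol, via aryl formate 3 (not isolated)
Conditions: mCPBA, CH2Cl2, 0 °C → rt; aq. NaHCO3/Na2S2O3 wash; then K2CO3 (cat.), MeOH, rt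
Reagents that add atoms: 3-chloroperbenzoic acid, OOC(=O)c1cccc(Cl)c1
Why: Dakin-type sequence in which Baeyer–Villiger oxidation of the electron-rich benzaldehyde proceeds with aryl migration (assisted by the para alkoxy group) and the resulting formate is removed by mild methanolysis that leaves the MOM ether intact.

Step 3
Reactants: 4 3-methoxy-4-(methoxymethoxy)phenol
Product: 5 3-methoxy-4-(methoxymethoxy)phenyl N,N-diethylcarbamate
Conditions: NaH, THF, 0 °C; Et2NCOCl, rt → 50 °C
Reagents that add atoms: N,N-diethylcarbamoyl chloride, CCN(CC)C(Cl)=O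
Why: O-carbamoylation of the sodium phenoxide installs a strong oxygen-based directing group for ortho-metalation that also keeps this oxygen (the future O1) distinct from the MOM-protected one.

Step 4
Reactants: 5 3-methoxy-4-(methoxymethoxy)phenyl N,N-diethylcarbamate; 6 prenyl bromide
Product: 9 3-methoxy-4-(methoxymethoxy)-2-(3-methylbut-2-en-1-yl)phenyl N,N-diethylcarbamate, via aryllithium 7 (not isolated), via arylcopper 8 (not isolated)
Conditions: s-BuLi, TMEDA, THF, −78 °C; CuBr·SMe2, −78 → −40 °C; then 6, −78 °C → rt
Reagents that add atoms: sec-butyllithium, [Li]C(C)CC (lithium of 7); CuBr·SMe2, Br[Cu].CSC (copper of 8)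
Why: Directed ortho-metalation should occur at the carbon flanked by the carbamate and methoxy groups (cooperative 1,3-directing effect), and transmetalation to monovalent copper suppresses the anionic ortho-Fries rearrangement and lets the arylcopper displace bromide at the primary carbon of prenyl bromide (allylic substitution).

Step 5
Reactants: 9 3-methoxy-4-(methoxymethoxy)-2-(3-methylbut-2-en-1-yl)phenyl N,N-diethylcarbamate
Product: 10 3-methoxy-4-(methoxymethoxy)-2-(3-methylbut-2-en-1-yl)phenol
Conditions: LiAlH4, THF, 0 °C → reflux; aq. potassium sodium tartrate (KNaC4H4O6) work-up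
Reagents that add atoms: none
Why: Reductive cleavage of the aryl carbamate (hydride attack at the carbamate carbonyl expels the phenoxide) frees the phenol without acid, so the MOM ether and the ortho-prenylphenol are not exposed to conditions that would cleave or cyclise them.

Step 6
Reactants: 10 3-methoxy-4-(methoxymethoxy)-2-(3-methylbut-2-en-1-yl)phenol
Product: 11 2-hydroxy-4-methoxy-5-(methoxymethoxy)-3-(3-methylbut-2-en-1-yl)benzaldehyde
Conditions: MgCl2, Et3N, (CH2O)n, MeCN, reflux; cold aq. citric acid work-up
Reagents that add atoms: paraformaldehyde (as formaldehyde), C=O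
Why: Casnati–Skattebøl ortho-formylation, in which the magnesium phenoxide delivers formaldehyde to the only unsubstituted ortho carbon and a second formaldehyde accepts hydride, so only one regioisomer can form and the basic medium spares the prenyl group and the MOM ether.

Step 7
Reactants: 11 2-hydroxy-4-methoxy-5-(methoxymethoxy)-3-(3-methylbut-2-en-1-yl)benzaldehyde
Product: 12 6-(hydroxymethyl)-3-methoxy-4-(methoxymethoxy)-2-(3-methylbut-2-en-1-yl)phenol
Conditions: NaBH4, MeOH, 0 °C; aq. NH4Cl work-up
Reagents that add atoms: none
Why: Chemoselective borohydride reduction of the aldehyde gives the salicyl alcohol, which is used promptly because it is electron-rich and ionises easily.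

Step 8
Reactants: 12 6-(hydroxymethyl)-3-methoxy-4-(methoxymethoxy)-2-(3-methylbut-2-en-1-yl)phenol; 13 triphenylphosphine hydrobromide
Product: 14 [2-hydroxy-4-methoxy-5-(methoxymethoxy)-3-(3-methylbut-2-en-1-yl)benzyl]triphenylphosphonium bromide
Conditions: 13 (1.05 equiv), MeCN, rt → 40 °C; precipitation with Et2O
Reagents that add atoms: none
Why: The standard preparation of 2-hydroxybenzylphosphonium salts (acid-promoted SN1-type substitution through the ortho-quinone methide or benzylic cation, trapped by triphenylphosphine) should run near room temperature here because the ortho hydroxyl and para methoxy groups stabilise the cation, which keeps the MOM ether and the ortho-prenylphenol out of harsher acid.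

Step 9
Reactants: 15 methyl 3-hydroxy-5-methoxybenzoate
Product: 16 methyl 3-methoxy-5-(methoxymethoxy)benzoate
Conditions: MOMCl, i-Pr2NEt, CH2Cl2, 0 °C → rt
Reagents that add atoms: chloromethyl methyl ether, COCCl
Why: Williamson-type O-alkylation protects the resorcinol hydroxyl with the same acetal as on the other ring, so that one acid treatment unmasks both phenols at the end.

Step 10
Reactants: 16 methyl 3-methoxy-5-(methoxymethoxy)benzoate
Product: 17 3-methoxy-5-(methoxymethoxy)benzoic acid
Conditions: LiOH, THF/MeOH/H2O, rt; then 1 M HCl to pH 4, 0 °C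
Reagents that add atoms: lithium hydroxide, [Li+].[OH-]
Why: Saponification of the methyl ester is followed by cold acidification only to pH 4, which protonates the carboxylate without cleaving the MOM ether.

Step 11
Reactants: 14 [2-hydroxy-4-methoxy-5-(methoxymethoxy)-3-(3-methylbut-2-en-1-yl)benzyl]triphenylphosphonium bromide; 17 3-methoxy-5-(methoxymethoxy)benzoic acid
Product: 19 [2-{[3-methoxy-5-(methoxymethoxy)benzoyl]oxy}-4-methoxy-5-(methoxymethoxy)-3-(3-methylbut-2-en-1-yl)benzyl]triphenylphosphonium bromide, via acid chloride 18 (not isolated)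
Conditions: 17, 1-chloro-N,N,2-trimethylprop-1-en-1-amine, CH2Cl2, 0 °C → rt; then 14, pyridine, DMAP (cat.), 0 °C → rt; aq. NaBr wash, precipitation with Et2O
Reagents that add atoms: 1-chloro-N,N,2-trimethylprop-1-en-1-amine, CC(C)=C(Cl)N(C)C (chlorine of 18)
Why: The α-chloroenamine converts the acid into its chloride without liberating HCl (so the MOM ether survives), and pyridine/DMAP-mediated esterification of the only free hydroxyl places the future C2 and its aryl group on the oxygen that becomes O1, while pyridine is too weak a base to form the ylide, so the salt can be isolated.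

Step 12
Reactants: 19 [2-{[3-methoxy-5-(methoxymethoxy)benzoyl]oxy}-4-methoxy-5-(methoxymethoxy)-3-(3-methylbut-2-en-1-yl)benzyl]triphenylphosphonium bromide
Product: 22 6-methoxy-5-(methoxymethoxy)-2-[3-methoxy-5-(methoxymethoxy)phenyl]-7-(3-methylbut-2-en-1-yl)benzofuran, via phosphonium ylide 20 (not isolated), via oxaphosphetane 21 (not isolated)
Conditions: Et3N (3 equiv), toluene, 110 °C
Reagents that add atoms: none
Why: Triethylamine reversibly removes a benzylic proton of 19 to give the semi-stabilised ylide 20, whose carbanionic carbon (future C3) adds to the carbonyl carbon of the adjacent aryl ester (future C2) to give oxaphosphetane 21, and syn-elimination of triphenylphosphine oxide then creates the C2=C3 double bond. The closest known reaction type is the intramolecular Wittig olefination of the ester carbonyl in O-acyl 2-hydroxybenzylphosphonium salts, a standard entry to 2-arylbenzofurans. The furan ring (O1–C2–C3–C3a–C7a) closes in a 5-exo-trig mode at carbon; esters are reluctant Wittig acceptors, but the reaction is intramolecular and the product ring is aromatic. The two stereocentres of 21 are transient and vanish on elimination, so no stereocontrol is required. The step needs chemoselectivity only (attack on the ester of the same molecule instead of intermolecular C-acylation or ester cleavage), which is secured by using isolated 19 free of acid chloride and a weak amine base that leaves the MOM ethers and the prenyl group untouched; the regiochemistry is fixed because the acyl group can only sit on the oxygen that becomes O1.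

Step 13
Reactants: 22 6-methoxy-5-(methoxymethoxy)-2-[3-methoxy-5-(methoxymethoxy)phenyl]-7-(3-methylbut-2-en-1-yl)benzofuran
Product: 23 dinklagein A, 2-(3-hydroxy-5-methoxyphenyl)-6-methoxy-7-(3-methylbut-2-en-1-yl)benzofuran-5-ol
Conditions: HCl (1.25 M in MeOH), 40 °C
Reagents that add atoms: none
Why: Acid-catalysed acetal exchange with methanol removes both aryl MOM ethers, and the prenyl group at C7 (between 6-OMe and O1) has no neighbouring free phenol, so chroman formation is not possible and the benzofuran is stable to this acid.

**Compound list**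

1 | vanillin | COc1cc(C=O)ccc1O | starting material
2 | 3-methoxy-4-(methoxymethoxy)benzaldehyde | COCOc1ccc(C=O)cc1OC | intermediate
3 | 3-methoxy-4-(methoxymethoxy)phenyl formate | COCOc1ccc(OC=O)cc1OC | intermediate
4 | 3-methoxy-4-(methoxymethoxy)phenol | COCOc1ccc(O)cc1OC | intermediate
5 | 3-methoxy-4-(methoxymethoxy)phenyl N,N-diethylcarbamate | CCN(CC)C(=O)Oc1ccc(OCOC)c(OC)c1 | intermediate
6 | prenyl bromide (1-bromo-3-methylbut-2-ene) | CC(C)=CCBr | starting material
7 | 2-lithio-3-methoxy-4-(methoxymethoxy)phenyl N,N-diethylcarbamate | CCN(CC)C(=O)Oc1ccc(OCOC)c(OC)c1[Li] | intermediate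
8 | 2-cuprio-3-methoxy-4-(methoxymethoxy)phenyl N,N-diethylcarbamate (arylcopper, monovalent copper) | CCN(CC)C(=O)Oc1ccc(OCOC)c(OC)c1[Cu] | intermediate
9 | 3-methoxy-4-(methoxymethoxy)-2-(3-methylbut-2-en-1-yl)phenyl N,N-diethylcarbamate | CCN(CC)C(=O)Oc1ccc(OCOC)c(OC)c1CC=C(C)C | intermediate
10 | 3-methoxy-4-(methoxymethoxy)-2-(3-methylbut-2-en-1-yl)phenol | COCOc1ccc(O)c(CC=C(C)C)c1OC | intermediate
11 | 2-hydroxy-4-methoxy-5-(methoxymethoxy)-3-(3-methylbut-2-en-1-yl)benzaldehyde | COCOc1cc(C=O)c(O)c(CC=C(C)C)c1OC | intermediate
12 | 6-(hydroxymethyl)-3-methoxy-4-(methoxymethoxy)-2-(3-methylbut-2-en-1-yl)phenol | COCOc1cc(CO)c(O)c(CC=C(C)C)c1OC | intermediate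
13 | triphenylphosphine hydrobromide | Br.c1ccc(cc1)P(c1ccccc1)c1ccccc1 | starting material
14 | [2-hydroxy-4-methoxy-5-(methoxymethoxy)-3-(3-methylbut-2-en-1-yl)benzyl]triphenylphosphonium bromide | [Br-].COCOc1cc(C[P+](c2ccccc2)(c2ccccc2)c2ccccc2)c(O)c(CC=C(C)C)c1OC | intermediate
15 | methyl 3-hydroxy-5-methoxybenzoate | COC(=O)c1cc(O)cc(OC)c1 | starting material
16 | methyl 3-methoxy-5-(methoxymethoxy)benzoate | COCOc1cc(OC)cc(C(=O)OC)c1 | intermediate
17 | 3-methoxy-5-(methoxymethoxy)benzoic acid | COCOc1cc(OC)cc(C(=O)O)c1 | intermediate
18 | 3-methoxy-5-(methoxymethoxy)benzoyl chloride | COCOc1cc(OC)cc(C(=O)Cl)c1 | intermediate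
19 | [2-{[3-methoxy-5-(methoxymethoxy)benzoyl]oxy}-4-methoxy-5-(methoxymethoxy)-3-(3-methylbut-2-en-1-yl)benzyl]triphenylphosphonium bromide | [Br-].COCOc1cc(C[P+](c2ccccc2)(c2ccccc2)c2ccccc2)c(OC(=O)c2cc(OC)cc(OCOC)c2)c(CC=C(C)C)c1OC | intermediate
20 | phosphonium ylide of 19 (benzylidenetriphenylphosphorane) | COCOc1cc(C=P(c2ccccc2)(c2ccccc2)c2ccccc2)c(OC(=O)c2cc(OC)cc(OCOC)c2)c(CC=C(C)C)c1OC | intermediate
21 | oxaphosphetane fused across C2–C3 of the 2,3-dihydrobenzofuran (transient; racemic, relative configuration not controlled and lost on elimination) | COCOc1cc2c(c(CC=C(C)C)c1OC)OC1(c3cc(OC)cc(OCOC)c3)OP(c3ccccc3)(c3ccccc3)(c3ccccc3)C21 | intermediate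
22 | 6-methoxy-5-(methoxymethoxy)-2-[3-methoxy-5-(methoxymethoxy)phenyl]-7-(3-methylbut-2-en-1-yl)benzofuran | COCOc1cc2cc(-c3cc(OC)cc(OCOC)c3)oc2c(CC=C(C)C)c1OC | intermediate
23 | dinklagein A, 2-(3-hydroxy-5-methoxyphenyl)-6-methoxy-7-(3-methylbut-2-en-1-yl)benzofuran-5-ol | COc1cc(O)cc(-c2cc3cc(O)c(OC)c(CC=C(C)C)c3o2)c1 | target

**Step count**

Total step count: 13. Longest linear sequence: 11 steps (steps 1–8, then 11–13); steps 9–10 form the two-step side branch to acid 17.

**Three steps most likely to fail**

Step 8 (phosphonium salt formation). The acidic phosphine salt may cleave the MOM acetal, or the free phenol may add across the protonated prenyl double bond to form a chroman, before the benzylic alcohol has been fully substituted. The fallback avoids acid altogether; it sets out from 12 and returns to the route at 19. Alcohol 12 would be acylated selectively at the phenoxide oxygen with acid chloride 18 (made as in step 11) under phase-transfer Schotten–Baumann conditions (aq. NaOH, CH2Cl2, Bu4NHSO4, 0 °C) to give the ester alcohol 2-(hydroxymethyl)-5-methoxy-4-(methoxymethoxy)-6-(3-methylbut-2-en-1-yl)phenyl 3-methoxy-5-(methoxymethoxy)benzoate F1. Appel bromination (CBr4, PPh3, CH2Cl2, 0 °C) would convert it into the benzylic bromide 2-(bromomethyl)-5-methoxy-4-(methoxymethoxy)-6-(3-methylbut-2-en-1-yl)phenyl 3-methoxy-5-(methoxymethoxy)benzoate F2. Quaternisation with PPh3 (toluene, 50 °C) would then give 19 directly, bypassing 14.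

Step 4 (ortho-metalation and prenylation). Allylic substitution by the hindered arylcopper may be slow and may go partly by attack at the tertiary end of prenyl bromide, giving the 1,1-dimethylallyl isomer; warming to force conversion invites anionic ortho-Fries rearrangement of any remaining aryllithium. The fallback sets out from 5 and returns at 9. The same metalation and transmetalation would be quenched with allyl bromide, which is more reactive and has two equivalent termini, to give 2-allyl-3-methoxy-4-(methoxymethoxy)phenyl N,N-diethylcarbamate F3. Olefin cross-metathesis of F3 with 2-methylbut-2-ene (second-generation Grubbs catalyst, RuCl2(=CHPh)(H2IMes)(PCy3), CH2Cl2, 40 °C) would convert the allyl group into the prenyl group of 9.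

Step 12 (intramolecular Wittig closure). The ylide may fail to add to the crowded, electron-rich aryl ester, and on prolonged heating the ester may be cleaved by acyl transfer, returning the phenol instead of the furan. The fallback forms the same C2=C3 bond by carbanion–aldehyde condensation; it sets out from 11 (with ester 16 as the source of the aryl fragment) and returns at 22. Ester 16 would be reduced (LiAlH4, THF, 0 °C) to [3-methoxy-5-(methoxymethoxy)phenyl]methanol F4 and brominated (CBr4, PPh3, CH2Cl2, 0 °C) to 1-(bromomethyl)-3-methoxy-5-(methoxymethoxy)benzene F5. O-Alkylation of salicylaldehyde 11 with F5 (K2CO3, DMF, 50 °C) would give 4-methoxy-2-{[3-methoxy-5-(methoxymethoxy)benzyl]oxy}-5-(methoxymethoxy)-3-(3-methylbut-2-en-1-yl)benzaldehyde F6. Treatment of F6 with the phosphazene base P4-t-Bu (toluene, 80–100 °C) would deprotonate the benzylic ether carbon, which adds to the ortho aldehyde and dehydrates to benzofuran 22, a known base-mediated route from 2-(benzyloxy)benzaldehydes to 2-arylbenzofurans.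

**Further compounds**

F1 | step 8 | 2-(hydroxymethyl)-5-methoxy-4-(methoxymethoxy)-6-(3-methylbut-2-en-1-yl)phenyl 3-methoxy-5-(methoxymethoxy)benzoate | COCOc1cc(CO)c(OC(=O)c2cc(OC)cc(OCOC)c2)c(CC=C(C)C)c1OC
F2 | step 8 | 2-(bromomethyl)-5-methoxy-4-(methoxymethoxy)-6-(3-methylbut-2-en-1-yl)phenyl 3-methoxy-5-(methoxymethoxy)benzoate | COCOc1cc(CBr)c(OC(=O)c2cc(OC)cc(OCOC)c2)c(CC=C(C)C)c1OC
F3 | step 4 | 2-allyl-3-methoxy-4-(methoxymethoxy)phenyl N,N-diethylcarbamate | CCN(CC)C(=O)Oc1ccc(OCOC)c(OC)c1CC=C
F4 | step 12 | [3-methoxy-5-(methoxymethoxy)phenyl]methanol | COCOc1cc(OC)cc(CO)c1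
F5 | step 12 | 1-(bromomethyl)-3-methoxy-5-(methoxymethoxy)benzene | COCOc1cc(OC)cc(CBr)c1
F6 | step 12 | 4-methoxy-2-{[3-methoxy-5-(methoxymethoxy)benzyl]oxy}-5-(methoxymethoxy)-3-(3-methylbut-2-en-1-yl)benzaldehyde | COCOc1cc(C=O)c(OCc2cc(OC)cc(OCOC)c2)c(CC=C(C)C)c1OC
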